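The oxolane is disconnected at C4'–C5'. Its ring atoms map onto a 4-methylidene-1,3-dioxolane: O1' sits between C5' (an acetaldehyde carbon) and C2' (the α-carbon of a hydroxy acid), C3' is the carboxyl carbon and C4' an added methylene. A Lewis-acid Petasis–Ferrier rearrangement of the enol acetal (5R)-5-(benzyloxymethyl)-2-methyl-4-methylidene-1,3-dioxolane, made from O-benzyl-D-serine, should close the oxolan-3-one ring and set C5' cis to C2' in one operation. Directed reduction then sets C3'. A formyl-ylide Wittig reaction and a Horner–Wadsworth–Emmons coupling with an orsellinate-derived isocoumarin-3-ylmethylphosphonate build the (E,E)-diene, and fluoride releases the target.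

Key step: step 4

Remark: 5 and 6 are drawn as the cis (2R,5R) isomers; the minor C2 epimers expected from step 2 are carried along unseparated because step 4 destroys the acetal centre, and C2' of the target (R) comes unchanged from the α-carbon of D-serine.

Step 1
Reactants: 1 O-benzyl-D-serine
Product: 3 (2R)-3-(benzyloxy)-2-hydroxypropanoic acid, via α-lactone 2 (not isolated)
Conditions: NaNO2, 1 M H2SO4 (aq), 0 °C → rt
Reagents that add atoms: water, O
Why: Diazotisation of an α-amino acid: the carboxylate displaces dinitrogen to give α-lactone 2 and water reopens it at the same carbon, so two inversions leave the centre R (net retention).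

Step 2
Reactants: 3 (2R)-3-(benzyloxy)-2-hydroxypropanoic acid; 4 acetaldehyde
Product: 5 (2R,5R)-5-(benzyloxymethyl)-2-methyl-1,3-dioxolan-4-one
Conditions: MeCHO (excess), p-TsOH·H2O (cat.), MgSO4, CH2Cl2, 0 °C → rt
Reagents that add atoms: none
Why: Acid-catalysed acetalisation of an α-hydroxy acid with an aldehyde (1,3-dioxolan-4-one formation) should favour the cis isomer under thermodynamic control, and the configuration at the new acetal centre is irrelevant to the later steps.

Step 3
Reactants: 5 (2R,5R)-5-(benzyloxymethyl)-2-methyl-1,3-dioxolan-4-one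
Product: 6 (2R,5R)-5-(benzyloxymethyl)-2-methyl-4-methylidene-1,3-dioxolane
Conditions: Cp2TiMe2, toluene, 65 °C, dark; filtration through basic alumina
Reagents that add atoms: dimethyltitanocene, C[Ti](C)(C1C=CC=C1)C1C=CC=C1
Why: Carbonyl methylenation with dimethyltitanocene (through Cp2Ti=CH2 and an oxatitanacyclobutane) converts lactone-type carbonyls into enol ethers under non-basic conditions, so C5 is not epimerised and no stereocentre changes.

Step 4
Reactants: 6 (2R,5R)-5-(benzyloxymethyl)-2-methyl-4-methylidene-1,3-dioxolane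
Product: 8 (2R,5S)-2-(benzyloxymethyl)-5-methyloxolan-3-one, via enolate–oxocarbenium zwitterion 7 (not isolated)
Conditions: Me2AlCl (2 equiv), CH2Cl2, −78 °C; NaHCO3 (aq) quench
Reagents that add atoms: none
Why: Petasis–Ferrier rearrangement: Me2AlCl binds the enol-ether oxygen and breaks the O3–C2 acetal bond to give zwitterion 7, an aluminium enolate tethered through O1 to an (E)-O-ethylidene oxocarbenium ion, and the enolate methylene carbon then adds to the oxocarbenium carbon to form the C4–C5 bond of the oxolanone. The closest known reaction type is the Lewis-acid rearrangement of 4-methylidene-1,3-dioxolanes (and of the homologous dioxanes) to cyclic β-alkoxy ketones. The ring closes in a formally 5-(enolendo)-endo-trig mode, which should be tolerated because the electrophile is a cationic, oxygen-stabilised carbon held beside the nucleophile in a contact ion pair. The new stereocentre C5 is controlled by C2 (from D-serine): in the envelope transition state the methyl of the (E)-oxocarbenium ion and the benzyloxymethyl arm both lie pseudo-equatorial, which places them cis. The step needs cis-2,5 diastereoselectivity and cleavage of the acetal C–O bond on the enol side; the first is secured by the single existing centre and the second by the better leaving-group ability of the enolate oxygen, while both acetal epimers converge on the same cation. A non-hydridic Lewis acid at low temperature should leave the ketone unreduced and avoid β-elimination of benzyl alcohol.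

Step 5
Reactants: 8 (2R,5S)-2-(benzyloxymethyl)-5-methyloxolan-3-one
Product: 9 (2R,5S)-2-(hydroxymethyl)-5-methyloxolan-3-one
Conditions: H2 (1 atm), Pd/C, EtOAc, rt; used crude
Reagents that add atoms: none
Why: Heterogeneous hydrogenolysis of a benzyl ether is neutral, so the dialkyl ketone is untouched and the α-centre C2 should not epimerise.

Step 6
Reactants: 9 (2R,5S)-2-(hydroxymethyl)-5-methyloxolan-3-one
Product: 10 (2R,3S,5S)-2-(hydroxymethyl)-5-methyloxolan-3-ol
Conditions: Me4NBH(OAc)3, MeCN/AcOH, −30 → 0 °C
Reagents that add atoms: none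
Why: Hydroxyl-directed (Evans–Saksena) reduction: the primary alcohol exchanges onto boron and hydride is delivered through a six-membered transition state to the ketone face that carries the C2 arm, so the new C3 hydroxyl ends trans to that arm (3S), against the steric bias an external hydride would follow.

Step 7
Reactants: 10 (2R,3S,5S)-2-(hydroxymethyl)-5-methyloxolan-3-ol
Product: 11 triethyl({(2R,3S,5S)-5-methyl-3-[(triethylsilyl)oxy]oxolan-2-yl}methoxy)silane
Conditions: Et3SiCl, imidazole, DMF, 0 °C → rt
Reagents that add atoms: chlorotriethylsilane, CC[Si](Cl)(CC)CC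
Why: Imidazole-promoted silyl ether formation on both hydroxyl groups touches no stereocentre.

Step 8
Reactants: 11 triethyl({(2R,3S,5S)-5-methyl-3-[(triethylsilyl)oxy]oxolan-2-yl}methoxy)silane
Product: 12 (2S,3S,5S)-5-methyl-3-[(triethylsilyl)oxy]oxolane-2-carbaldehyde
Conditions: (COCl)2, DMSO, CH2Cl2, −78 → −35 °C; then Et3N, −78 → 0 °C
Reagents that add atoms: none
Why: Swern oxidation applied directly to a bis-triethylsilyl ether: the chlorosulfonium species cleaves only the less hindered primary silyl ether and oxidises it to the aldehyde, the secondary silyl ether stays, and the cold amine step should neither epimerise C2 nor eliminate the β-silyloxy group (the descriptor at C2 becomes S only through ligand priorities).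

Step 9
Reactants: 12 (2S,3S,5S)-5-methyl-3-[(triethylsilyl)oxy]oxolane-2-carbaldehyde
Product: 13 (2E)-3-{(2R,3S,5S)-5-methyl-3-[(triethylsilyl)oxy]oxolan-2-yl}prop-2-enal
Conditions: Ph3P=CHCHO, toluene, 70 °C
Reagents that add atoms: (triphenylphosphoranylidene)acetaldehyde, O=CC=P(c1ccccc1)(c1ccccc1)c1ccccc1
Why: Wittig olefination with a stabilised formyl ylide under neutral conditions should give the (E)-enal and spare the base-sensitive α-alkoxy aldehyde centre.

Step 10
Reactants: 14 methyl 2,4-dihydroxy-6-methylbenzoate (methyl orsellinate)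
Product: 15 methyl 3-chloro-4,6-dihydroxy-2-methylbenzoate
Conditions: SO2Cl2 (1.0 equiv), Et2O, 0 °C → rt; recrystallisation
Reagents that add atoms: sulfuryl chloride, O=S(=O)(Cl)Cl
Why: Electrophilic aromatic chlorination: the free ring position para to the hydrogen-bonded hydroxyl and next to the methyl group should react first, one equivalent limits dichlorination, and the minor regioisomer is removed by crystallisation.

Step 11
Reactants: 15 methyl 3-chloro-4,6-dihydroxy-2-methylbenzoate
Product: 16 methyl 3-chloro-4,6-bis(methoxymethoxy)-2-methylbenzoate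
Conditions: NaH, MeOCH2Cl, DMF, 0 °C → rt
Reagents that add atoms: chloromethyl methyl ether, COCCl
Why: Williamson-type O-alkylation of both phenoxides gives acetal-protected phenols that tolerate the lithium amide of the next step.

Step 12
Reactants: 16 methyl 3-chloro-4,6-bis(methoxymethoxy)-2-methylbenzoate
Product: 17 methyl 3-chloro-2-(3-chloro-2-oxopropyl)-4,6-bis(methoxymethoxy)benzoate
Conditions: LiN(iPr)2 (1.05 equiv), THF, −78 °C; then ClCH2C(O)N(OMe)Me, −78 → −20 °C; NH4Cl (aq)
Reagents that add atoms: 2-chloro-N-methoxy-N-methylacetamide, CON(C)C(=O)CCl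
Why: Lateral lithiation of the ortho-toluate (benzylic anion stabilised by the flanked ester) followed by Weinreb-amide acylation, whose chelated tetrahedral adduct prevents over-addition and releases the chloromethyl ketone only on work-up.

Step 13
Reactants: 17 methyl 3-chloro-2-(3-chloro-2-oxopropyl)-4,6-bis(methoxymethoxy)benzoate
Product: 19 5-chloro-3-(chloromethyl)-6,8-dihydroxy-1H-isochromen-1-one, via dihydroxy keto ester 18 (not isolated)
Conditions: 3 M HCl (aq), THF, 50 °C; then p-TsOH·H2O (cat.), toluene, 100 °C (MeOH distilled off)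
Reagents that add atoms: none
Why: Acid hydrolysis of the methoxymethyl acetals gives 18, whose arene-conjugated enol attacks the ortho ester carbonyl (acid-catalysed enol lactonisation, 6-exo-trig at the ester carbon) with loss of methanol to give the isocoumarin.

Step 14
Reactants: 19 5-chloro-3-(chloromethyl)-6,8-dihydroxy-1H-isochromen-1-one
Product: 20 6,8-bis[(tert-butyldimethylsilyl)oxy]-5-chloro-3-(chloromethyl)-1H-isochromen-1-one
Conditions: t-BuMe2SiOTf, 2,6-lutidine, CH2Cl2, 0 °C
Reagents that add atoms: tert-butyldimethylsilyl trifluoromethanesulfonate, CC(C)(C)[Si](C)(C)OS(=O)(=O)C(F)(F)F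
Why: Silylation of both phenols with a silyl triflate and a hindered, non-nucleophilic base, chosen so that the allylic chloride is not displaced and the phenols can later be freed by fluoride.

Step 15
Reactants: 20 6,8-bis[(tert-butyldimethylsilyl)oxy]-5-chloro-3-(chloromethyl)-1H-isochromen-1-one
Product: 21 diethyl ({6,8-bis[(tert-butyldimethylsilyl)oxy]-5-chloro-1-oxo-1H-isochromen-3-yl}methyl)phosphonate
Conditions: P(OEt)3 (neat), 130 °C
Reagents that add atoms: triethyl phosphite, CCOP(OCC)OCC
Why: Michaelis–Arbuzov reaction: the phosphite displaces the primary allylic-type chloride and chloride then dealkylates the ethoxyphosphonium ion.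

Step 16
Reactants: 21 diethyl ({6,8-bis[(tert-butyldimethylsilyl)oxy]-5-chloro-1-oxo-1H-isochromen-3-yl}methyl)phosphonate; 13 (2E)-3-{(2R,3S,5S)-5-methyl-3-[(triethylsilyl)oxy]oxolan-2-yl}prop-2-enal
Product: 22 6,8-bis[(tert-butyldimethylsilyl)oxy]-5-chloro-3-[(1E,3E)-4-{(2R,3S,5S)-5-methyl-3-[(triethylsilyl)oxy]oxolan-2-yl}buta-1,3-dien-1-yl]-1H-isochromen-1-one
Conditions: LiN(SiMe3)2, THF, −78 °C; then 13, −78 → 0 °C
Reagents that add atoms: none
Why: Horner–Wadsworth–Emmons olefination: the phosphonate anion, stabilised by the phosphoryl group and the isocoumarin π-system, adds to the enal (no enolisable α-centre), and reversible addition with syn-elimination should give the new alkene E, so the diene is E,E and the stereocentres are untouched.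

Step 17
Reactants: 22 6,8-bis[(tert-butyldimethylsilyl)oxy]-5-chloro-3-[(1E,3E)-4-{(2R,3S,5S)-5-methyl-3-[(triethylsilyl)oxy]oxolan-2-yl}buta-1,3-dien-1-yl]-1H-isochromen-1-one
Product: 23 5-chloro-6,8-dihydroxy-3-{(1E,3E)-4-[(2R,3S,5S)-3-hydroxy-5-methyloxolan-2-yl]buta-1,3-dien-1-yl}-1H-isochromen-1-one
Conditions: HF·pyridine, pyridine, THF, 0 °C → rt
Reagents that add atoms: none
Why: Fluoride-mediated desilylation removes the two aryl silyl ethers and the secondary triethylsilyl ether under buffered conditions that should spare the enol lactone, the diene and the allylic C2'–O bond.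

Compound list
1 | O-benzyl-D-serine | N[C@H](COCc1ccccc1)C(=O)O | starting material
2 | (3S)-3-(benzyloxymethyl)oxiran-2-one (α-lactone, not isolated) | O=C1O[C@H]1COCc2ccccc2 | intermediate
3 | (2R)-3-(benzyloxy)-2-hydroxypropanoic acid | O[C@H](COCc1ccccc1)C(=O)O | intermediate
4 | acetaldehyde | CC=O | starting material
5 | (2R,5R)-5-(benzyloxymethyl)-2-methyl-1,3-dioxolan-4-one (cis) | O=C1O[C@H](C)O[C@@H]1COCc2ccccc2 | intermediate
6 | (2R,5R)-5-(benzyloxymethyl)-2-methyl-4-methylidene-1,3-dioxolane (cis) | C=C1O[C@H](C)O[C@@H]1COCc2ccccc2 | intermediate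
7 | chlorodimethylaluminate enolate–(E)-O-ethylidene oxocarbenium zwitterion from ring-opened 6 (not isolated) | C=C(O[Al-](C)(C)Cl)[C@@H](COCc1ccccc1)/[O+]=C/C | intermediate
8 | (2R,5S)-2-(benzyloxymethyl)-5-methyloxolan-3-one | C[C@H]1CC(=O)[C@@H](COCc2ccccc2)O1 | intermediate
9 | (2R,5S)-2-(hydroxymethyl)-5-methyloxolan-3-one | C[C@H]1CC(=O)[C@@H](CO)O1 | intermediate
10 | (2R,3S,5S)-2-(hydroxymethyl)-5-methyloxolan-3-ol | C[C@H]1C[C@H](O)[C@@H](CO)O1 | intermediate
11 | triethyl({(2R,3S,5S)-5-methyl-3-[(triethylsilyl)oxy]oxolan-2-yl}methoxy)silane | C[C@H]1C[C@H](O[Si](CC)(CC)CC)[C@@H](CO[Si](CC)(CC)CC)O1 | intermediate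
12 | (2S,3S,5S)-5-methyl-3-[(triethylsilyl)oxy]oxolane-2-carbaldehyde | C[C@H]1C[C@H](O[Si](CC)(CC)CC)[C@@H](C=O)O1 | intermediate
13 | (2E)-3-{(2R,3S,5S)-5-methyl-3-[(triethylsilyl)oxy]oxolan-2-yl}prop-2-enal | C[C@H]1C[C@H](O[Si](CC)(CC)CC)[C@@H](/C=C/C=O)O1 | intermediate
14 | methyl 2,4-dihydroxy-6-methylbenzoate | COC(=O)c1c(C)cc(O)cc1O | starting material
15 | methyl 3-chloro-4,6-dihydroxy-2-methylbenzoate | COC(=O)c1c(C)c(Cl)c(O)cc1O | intermediate
16 | methyl 3-chloro-4,6-bis(methoxymethoxy)-2-methylbenzoate | COC(=O)c1c(C)c(Cl)c(OCOC)cc1OCOC | intermediate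
17 | methyl 3-chloro-2-(3-chloro-2-oxopropyl)-4,6-bis(methoxymethoxy)benzoate | COC(=O)c1c(CC(=O)CCl)c(Cl)c(OCOC)cc1OCOC | intermediate
18 | methyl 3-chloro-2-(3-chloro-2-oxopropyl)-4,6-dihydroxybenzoate (not isolated) | COC(=O)c1c(CC(=O)CCl)c(Cl)c(O)cc1O | intermediate
19 | 5-chloro-3-(chloromethyl)-6,8-dihydroxy-1H-isochromen-1-one | ClCc1cc2c(Cl)c(O)cc(O)c2c(=O)o1 | intermediate
20 | 6,8-bis[(tert-butyldimethylsilyl)oxy]-5-chloro-3-(chloromethyl)-1H-isochromen-1-one | ClCc1cc2c(Cl)c(O[Si](C)(C)C(C)(C)C)cc(O[Si](C)(C)C(C)(C)C)c2c(=O)o1 | intermediate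
21 | diethyl ({6,8-bis[(tert-butyldimethylsilyl)oxy]-5-chloro-1-oxo-1H-isochromen-3-yl}methyl)phosphonate | CCOP(=O)(OCC)Cc1cc2c(Cl)c(O[Si](C)(C)C(C)(C)C)cc(O[Si](C)(C)C(C)(C)C)c2c(=O)o1 | intermediate
22 | 6,8-bis[(tert-butyldimethylsilyl)oxy]-5-chloro-3-[(1E,3E)-4-{(2R,3S,5S)-5-methyl-3-[(triethylsilyl)oxy]oxolan-2-yl}buta-1,3-dien-1-yl]-1H-isochromen-1-one | C[C@H]1C[C@H](O[Si](CC)(CC)CC)[C@@H](/C=C/C=C/c2cc3c(Cl)c(O[Si](C)(C)C(C)(C)C)cc(O[Si](C)(C)C(C)(C)C)c3c(=O)o2)O1 | intermediate
23 | 5-chloro-6,8-dihydroxy-3-{(1E,3E)-4-[(2R,3S,5S)-3-hydroxy-5-methyloxolan-2-yl]buta-1,3-dien-1-yl}-1H-isochromen-1-one | C[C@H]1C[C@H](O)[C@@H](/C=C/C=C/c2cc3c(Cl)c(O)cc(O)c3c(=O)o2)O1 | target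

Total step count: 17. Longest linear sequence: 11 steps (steps 1–9, 16 and 17, from 1); the isocoumarin branch (steps 10–15) joins at step 16.

Steps most likely to fail

Step 4. The acid-labile enol acetal may ionise without productive recombination (hydrolysis or oligomerisation), the ring closure may lose its cis selectivity, or the product may lose benzyl alcohol by β-elimination under the Lewis acid. The fallback closes the ring at O1–C5 instead of C4–C5 and sets out from hydroxy acid 3. Amide coupling with MeNH(OMe)·HCl (EDC·HCl, N-methylmorpholine, CH2Cl2) should give the Weinreb amide (2R)-3-(benzyloxy)-2-hydroxy-N-methoxy-N-methylpropanamide F1. Excess MeCH=CHMgBr (THF, 0 °C) should then give the α'-hydroxy enone (2R,4E)-1-(benzyloxy)-2-hydroxyhex-4-en-3-one F2. Acid-catalysed intramolecular oxa-Michael addition (p-TsOH cat., CH2Cl2) is reversible, so it should settle on the more stable cis ketone and rejoin the route at 8.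

Step 12. The hindered toluate anion may be quenched by proton transfer from the α-chloro amide, or may be alkylated at the chloromethyl carbon instead of adding to the carbonyl. The fallback sets out from 16 with the same lateral lithiation, but acylates with t-BuMe2SiOCH2C(O)N(OMe)Me, which has no displaceable halide. This should give methyl 2-{3-[(tert-butyldimethylsilyl)oxy]-2-oxopropyl}-3-chloro-4,6-bis(methoxymethoxy)benzoate F3. The acid treatment of step 13 (aqueous HCl, then p-TsOH in hot toluene) should remove the acetals and the silyl group and lactonise to 5-chloro-6,8-dihydroxy-3-(hydroxymethyl)-1H-isochromen-1-one F4. Appel chlorination (PPh3, CCl4, MeCN), which converts the primary allylic alcohol and leaves phenols alone, rejoins the route at 19.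

Step 6. Facial selectivity may be poor if intermolecular hydride transfer to the activated α-alkoxy ketone competes with internal delivery, and the small hydroxy ketone may suffer retro-aldol cleavage or β-elimination. The fallback sets C3 by inversion and sets out from 8, with the benzyl ether still in place. LiBH(s-Bu)3 (THF, −78 °C) should attack the face opposite both ring substituents and give the all-cis alcohol (2R,3R,5S)-2-(benzyloxymethyl)-5-methyloxolan-3-ol F5. Mitsunobu inversion (4-nitrobenzoic acid, PPh3, DIAD, THF) should give (2R,3S,5S)-2-(benzyloxymethyl)-5-methyloxolan-3-yl 4-nitrobenzoate F6. Methanolysis (K2CO3, MeOH) should give (2R,3S,5S)-2-(benzyloxymethyl)-5-methyloxolan-3-ol F7, and hydrogenolysis (H2, Pd/C, EtOAc) rejoins the route at 10.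

Further compounds
F1 | step 4 | (2R)-3-(benzyloxy)-2-hydroxy-N-methoxy-N-methylpropanamide | CON(C)C(=O)[C@H](O)COCc1ccccc1
F2 | step 4 | (2R,4E)-1-(benzyloxy)-2-hydroxyhex-4-en-3-one | C/C=C/C(=O)[C@H](O)COCc1ccccc1
F3 | step 12 | methyl 2-{3-[(tert-butyldimethylsilyl)oxy]-2-oxopropyl}-3-chloro-4,6-bis(methoxymethoxy)benzoate | COC(=O)c1c(CC(=O)CO[Si](C)(C)C(C)(C)C)c(Cl)c(OCOC)cc1OCOC
F4 | step 12 | 5-chloro-6,8-dihydroxy-3-(hydroxymethyl)-1H-isochromen-1-one | OCc1cc2c(Cl)c(O)cc(O)c2c(=O)o1
F5 | step 6 | (2R,3R,5S)-2-(benzyloxymethyl)-5-methyloxolan-3-ol | C[C@H]1C[C@@H](O)[C@@H](COCc2ccccc2)O1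
F6 | step 6 | (2R,3S,5S)-2-(benzyloxymethyl)-5-methyloxolan-3-yl 4-nitrobenzoate | C[C@H]1C[C@H](OC(=O)c2ccc(cc2)[N+](=O)[O-])[C@@H](COCc3ccccc3)O1
F7 | step 6 | (2R,3S,5S)-2-(benzyloxymethyl)-5-methyloxolan-3-ol | C[C@H]1C[C@H](O)[C@@H](COCc2ccccc2)O1
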